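**Retrosynthetic overview**
1. The ester C–O bond is made last, from commercial alpha-linolenic acid and the monocyclic C20 allylic alcohol (Steglich esterification).
2. Ring atoms: C1 = stereocentre bearing the side chain, C2 = methyl-bearing alkene carbon, C3 = alkene CH, C4 and C5 = CH2, C6 = CMe2. This cyclohexene (ring A) is the only ring and is closed once, at the C1–C6 bond of an open chain.
3. Enabling feature: C1 is both allylic to C2=C3 and bonded to the fully substituted C6, so C1–C6 is the union of an allyl terminus with a tertiary cation. A silyl group on C3 and a carboxyl group on C6 turn this into an anodic decarboxylative, allylsilane-terminated cyclisation in which both auxiliaries leave.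
4. The C3 silane stereocentre comes from a catalytic enantioselective conjugate silylation of a dienoate and is relayed to C1 by anti SE2' attack.
5. All 15 carbons of (E,E)-farnesol become the side chain, C1, C2, its methyl and C3. C4 and C5 come from a two-carbon Wittig unit, and C6 with its two methyls from isobutyric acid.

Key step: step 9

Assumption: both antipodes of the carbene precursor in step 5 are accessible from commercial (R,R)- and (S,S)-1,2-diphenylethylenediamine, and the antipode that delivers the (S)-silane is used.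

Step 1
Reactants: 1 (2E,6E)-farnesol
Product: 2 tert-butyldiphenylsilyl ether of (2E,6E)-farnesol
Conditions: TBDPSCl, imidazole, CH2Cl2, 0 °C to rt
Reagents that add atoms: tert-butyl(chloro)diphenylsilane, CC(C)(C)[Si](Cl)(c1ccccc1)c1ccccc1
Why: Silyl ether protection of the primary allylic alcohol; this group should withstand the oxidants, ylide, alkoxide, LiAlH4, LDA and electrolysis that follow, and fluoride is used only after the other silyl group has left.

Step 2
Reactants: 2 tert-butyldiphenylsilyl ether of (2E,6E)-farnesol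
Product: 3 (2E,6E,10E)-12-[(tert-butyldiphenylsilyl)oxy]-2,6,10-trimethyldodeca-2,6,10-trien-1-ol
Conditions: SeO2 (cat.), t-BuOOH, salicylic acid (cat.), CH2Cl2, 0 °C to rt
Reagents that add atoms: tert-butyl hydroperoxide, CC(C)(C)OO (terminal source of the new oxygen, passed on through SeO2, O=[Se]=O)
Why: Riley allylic oxidation in its catalytic form, in which the ene reaction and 2,3-sigmatropic shift occur at the most electron-rich, least hindered terminal alkene and oxidise the methyl group trans to the chain, so the (E)-allylic alcohol should result while the alkene next to the silyloxymethyl group is inductively deactivated.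

Step 3
Reactants: 3 (2E,6E,10E)-12-[(tert-butyldiphenylsilyl)oxy]-2,6,10-trimethyldodeca-2,6,10-trien-1-ol
Product: 4 (2E,6E,10E)-12-[(tert-butyldiphenylsilyl)oxy]-2,6,10-trimethyldodeca-2,6,10-trienal
Conditions: activated MnO2, CH2Cl2, rt
Reagents that add atoms: none
Why: Chemoselective MnO2 oxidation of an allylic alcohol to the enal without E/Z isomerisation, and any enal already formed in step 2 converges on the same product.

Step 4
Reactants: 4 (2E,6E,10E)-12-[(tert-butyldiphenylsilyl)oxy]-2,6,10-trimethyldodeca-2,6,10-trienal; 5 ethyl (triphenylphosphoranylidene)acetate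
Product: 6 ethyl (2E,4E,8E,12E)-14-[(tert-butyldiphenylsilyl)oxy]-4,8,12-trimethyltetradeca-2,4,8,12-tetraenoate
Conditions: 5, toluene, 60 °C
Reagents that add atoms: ethyl (triphenylphosphoranylidene)acetate 5, CCOC(=O)C=P(c1ccccc1)(c1ccccc1)c1ccccc1
Why: Wittig olefination with a stabilised ylide, which is (E)-selective and adds C4 and C5 in the form of a dienoate acceptor.

Step 5
Reactants: 6 ethyl (2E,4E,8E,12E)-14-[(tert-butyldiphenylsilyl)oxy]-4,8,12-trimethyltetradeca-2,4,8,12-tetraenoate
Product: 8 ethyl (3S,4E,8E,12E)-14-[(tert-butyldiphenylsilyl)oxy]-3-[dimethyl(phenyl)silyl]-4,8,12-trimethyltetradeca-4,8,12-trienoate, via pinacolboron ketene acetal 7 (not isolated)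
Conditions: PhMe2Si–Bpin, CuCl (cat.), chiral C1-symmetric N,N'-diaryl-4,5-diphenylimidazolinium tetrafluoroborate (cat.), NaOt-Bu (cat.), THF, −78 °C; then H2O
Reagents that add atoms: (dimethylphenylsilyl)boronic acid pinacol ester, C[Si](C)(c1ccccc1)B1OC(C)(C)C(C)(C)O1
Why: Enantioselective copper-catalysed conjugate silylation through an NHC–Cu–SiMe2Ph species, a reaction type established for acyclic dienoates, which take up silicon 1,4 at the beta carbon; the chiral carbene selects the alkene face and thereby sets the (S)-configured C3 silane, and 1,6-addition is disfavoured by the substituents on the gamma and delta carbons.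

Step 6
Reactants: 8 ethyl (3S,4E,8E,12E)-14-[(tert-butyldiphenylsilyl)oxy]-3-[dimethyl(phenyl)silyl]-4,8,12-trimethyltetradeca-4,8,12-trienoate
Product: 9 (3S,4E,8E,12E)-14-[(tert-butyldiphenylsilyl)oxy]-3-[dimethyl(phenyl)silyl]-4,8,12-trimethyltetradeca-4,8,12-trien-1-ol
Conditions: LiAlH4, Et2O, 0 °C; aqueous NaOH work-up
Reagents that add atoms: none
Why: Hydride reduction of the ester to the primary alcohol, to which the silyl ether, the allylsilane and the isolated alkenes are inert, and which cannot touch the silane stereocentre beta to the carbonyl group.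

Step 7
Reactants: 9 (3S,4E,8E,12E)-14-[(tert-butyldiphenylsilyl)oxy]-3-[dimethyl(phenyl)silyl]-4,8,12-trimethyltetradeca-4,8,12-trien-1-ol
Product: 10 [(3S,4E,8E,12E)-14-[(tert-butyldiphenylsilyl)oxy]-1-iodo-4,8,12-trimethyltetradeca-4,8,12-trien-3-yl]dimethyl(phenyl)silane
Conditions: PPh3, imidazole, I2 premixed in CH2Cl2 at 0 °C, then 9
Reagents that add atoms: iodine, II
Why: Appel-type iodination by SN2 displacement at the primary carbon of the alkoxyphosphonium salt, with premixing of the reagents so that no free iodine remains to iododesilylate the allylsilane.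

Step 8
Reactants: 10 [(3S,4E,8E,12E)-14-[(tert-butyldiphenylsilyl)oxy]-1-iodo-4,8,12-trimethyltetradeca-4,8,12-trien-3-yl]dimethyl(phenyl)silane; 11 isobutyric acid
Product: 13 (5S,6E,10E,14E)-16-[(tert-butyldiphenylsilyl)oxy]-5-[dimethyl(phenyl)silyl]-2,2,6,10,14-pentamethylhexadeca-6,10,14-trienoic acid, via dilithium enediolate of isobutyric acid 12 (not isolated)
Conditions: 11, LDA (LiN(i-Pr)2, 2 equiv per 11), THF, 0 to 40 °C; then 10, DMPU, 0 °C to rt; cold dilute HCl
Reagents that add atoms: isobutyric acid 11, CC(C)C(=O)O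
Why: Alkylation of a carboxylic acid dianion by SN2 attack on the unhindered primary iodide, which builds the quaternary C6 with both methyl groups and gives the free acid directly, so no hindered ester has to be hydrolysed.

Step 9
Reactants: 13 (5S,6E,10E,14E)-16-[(tert-butyldiphenylsilyl)oxy]-5-[dimethyl(phenyl)silyl]-2,2,6,10,14-pentamethylhexadeca-6,10,14-trienoic acid
Product: 16 tert-butyldiphenylsilyl ether of (2E,6E)-3,7-dimethyl-9-[(1S)-2,6,6-trimethylcyclohex-2-en-1-yl]nona-2,6-dien-1-ol, via tertiary carbocation 14 (not isolated), via beta-silyl cyclohexyl cation 15 (not isolated)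
Conditions: undivided cell, graphite anode, Pt cathode, anode potential held at the carboxylate wave until about 2.2 F/mol have passed, 2,4,6-collidine, (CF3)2CHOH (5 equiv), n-Bu4NPF6, CH2Cl2, 0 °C; aq. NaHCO3
Reagents that add atoms: none
Why: Proposed new method: two-electron oxidation of the collidinium carboxylate of 13 at graphite expels CO2 and places the tertiary cation 14 exactly at C6 without any Brønsted or Lewis acid, the C1=C2 allylsilane captures it to give the hyperconjugatively stabilised cation 15, and transfer of the silyl group to hexafluoroisopropanol leaves the C2=C3 alkene. The closest known reaction types are the Hofer-Moest (non-Kolbe) electrolysis of tertiary carboxylic acids with capture of the cation by a heteroatom nucleophile and the Lewis acid induced tert-alkylation or cyclisation of allylsilanes (Hosomi-Sakurai type SE2' reaction), whose union in one carbocyclisation has not been shown. Ring A closes at C6–C1 in the 6-endo-trig mode at the C1=C2 alkene through a chair-like transition state, because the 5-exo mode would put the charge on a secondary carbon out of reach of silicon. The new C1 stereocentre is controlled by the C3 silane stereocentre: the C3–Si bond has to stand parallel to the alkene p orbitals, allylic 1,2-strain against the C2 methyl keeps C3–H rather than silicon in the alkene plane, the tether can then reach only the face anti to silicon, and with the (E)-alkene holding the side chain equatorial the (5S)-silane should be translated into (S)-C1. The step needs site selectivity among four alkenes (secured by the carboxylate, an anion that should be oxidised before the allylsilane and well before the isolated alkenes), the alpha position of the new alkene (secured by loss of silicon instead of a proton) and a stop after one ring (secured because 15 is a far weaker electrophile than a bare tertiary cation and is desilylated before the next alkene can attack).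

Step 10
Reactants: 16 tert-butyldiphenylsilyl ether of (2E,6E)-3,7-dimethyl-9-[(1S)-2,6,6-trimethylcyclohex-2-en-1-yl]nona-2,6-dien-1-ol
Product: 17 (2E,6E)-3,7-dimethyl-9-[(1S)-2,6,6-trimethylcyclohex-2-en-1-yl]nona-2,6-dien-1-ol
Conditions: n-Bu4NF (TBAF), THF, 0 °C to rt
Reagents that add atoms: none
Why: Fluoride-induced silyl ether cleavage driven by the strong Si–F bond, in a non-acidic medium that leaves the ring alkene in its position and the C1 stereocentre untouched.

Step 11
Reactants: 17 (2E,6E)-3,7-dimethyl-9-[(1S)-2,6,6-trimethylcyclohex-2-en-1-yl]nona-2,6-dien-1-ol; 18 alpha-linolenic acid, (9Z,12Z,15Z)-octadeca-9,12,15-trienoic acid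
Product: 20 (2E,6E)-3,7-dimethyl-9-[(1S)-2,6,6-trimethylcyclohex-2-en-1-yl]nona-2,6-dien-1-yl (9Z,12Z,15Z)-octadeca-9,12,15-trienoate, via linolenoyl O-acylisourea 19 (not isolated)
Conditions: 18, DCC, DMAP (cat.), CH2Cl2, 0 °C to rt, argon, dark
Reagents that add atoms: alpha-linolenic acid 18, CC/C=C\C/C=C\C/C=C\CCCCCCCC(=O)O
Why: Steglich esterification (carbodiimide activation with DMAP acyl transfer) under neutral conditions at or below room temperature, which should keep the skipped (Z,Z,Z)-triene from isomerising or moving into conjugation.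

**Compound list**
1 | (2E,6E)-farnesol | OC/C=C(\C)CC/C=C(\C)CCC=C(C)C | starting material
2 | tert-butyldiphenylsilyl ether of (2E,6E)-farnesol | CC(C)(C)[Si](c1ccccc1)(c1ccccc1)OC/C=C(\C)CC/C=C(\C)CCC=C(C)C | intermediate
3 | (2E,6E,10E)-12-[(tert-butyldiphenylsilyl)oxy]-2,6,10-trimethyldodeca-2,6,10-trien-1-ol | CC(C)(C)[Si](c1ccccc1)(c1ccccc1)OC/C=C(\C)CC/C=C(\C)CC/C=C(\C)CO | intermediate
4 | (2E,6E,10E)-12-[(tert-butyldiphenylsilyl)oxy]-2,6,10-trimethyldodeca-2,6,10-trienal | CC(C)(C)[Si](c1ccccc1)(c1ccccc1)OC/C=C(\C)CC/C=C(\C)CC/C=C(\C)C=O | intermediate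
5 | ethyl (triphenylphosphoranylidene)acetate | CCOC(=O)C=P(c1ccccc1)(c1ccccc1)c1ccccc1 | starting material
6 | ethyl (2E,4E,8E,12E)-14-[(tert-butyldiphenylsilyl)oxy]-4,8,12-trimethyltetradeca-2,4,8,12-tetraenoate | CC(C)(C)[Si](c1ccccc1)(c1ccccc1)OC/C=C(\C)CC/C=C(\C)CC/C=C(\C)/C=C/C(=O)OCC | intermediate
7 | pinacolboron ketene acetal of 8 (enolate geometry not defined, not isolated) | CC(C)(C)[Si](c1ccccc1)(c1ccccc1)OC/C=C(\C)CC/C=C(\C)CC/C=C(\C)[C@H](C=C(OCC)OB1OC(C)(C)C(C)(C)O1)[Si](C)(C)c1ccccc1 | intermediate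
8 | ethyl (3S,4E,8E,12E)-14-[(tert-butyldiphenylsilyl)oxy]-3-[dimethyl(phenyl)silyl]-4,8,12-trimethyltetradeca-4,8,12-trienoate | CC(C)(C)[Si](c1ccccc1)(c1ccccc1)OC/C=C(\C)CC/C=C(\C)CC/C=C(\C)[C@H](CC(=O)OCC)[Si](C)(C)c1ccccc1 | intermediate
9 | (3S,4E,8E,12E)-14-[(tert-butyldiphenylsilyl)oxy]-3-[dimethyl(phenyl)silyl]-4,8,12-trimethyltetradeca-4,8,12-trien-1-ol | CC(C)(C)[Si](c1ccccc1)(c1ccccc1)OC/C=C(\C)CC/C=C(\C)CC/C=C(\C)[C@H](CCO)[Si](C)(C)c1ccccc1 | intermediate
10 | [(3S,4E,8E,12E)-14-[(tert-butyldiphenylsilyl)oxy]-1-iodo-4,8,12-trimethyltetradeca-4,8,12-trien-3-yl]dimethyl(phenyl)silane | CC(C)(C)[Si](c1ccccc1)(c1ccccc1)OC/C=C(\C)CC/C=C(\C)CC/C=C(\C)[C@H](CCI)[Si](C)(C)c1ccccc1 | intermediate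
11 | isobutyric acid | CC(C)C(=O)O | starting material
12 | dilithium enediolate of isobutyric acid (not isolated) | [Li+].[Li+].CC(C)=C([O-])[O-] | intermediate
13 | (5S,6E,10E,14E)-16-[(tert-butyldiphenylsilyl)oxy]-5-[dimethyl(phenyl)silyl]-2,2,6,10,14-pentamethylhexadeca-6,10,14-trienoic acid | CC(C)(C)[Si](c1ccccc1)(c1ccccc1)OC/C=C(\C)CC/C=C(\C)CC/C=C(\C)[C@H](CCC(C)(C)C(=O)O)[Si](C)(C)c1ccccc1 | intermediate
14 | tertiary carbocation at C6 formed by loss of CO2 from 13 (not isolated) | CC(C)(C)[Si](c1ccccc1)(c1ccccc1)OC/C=C(\C)CC/C=C(\C)CC/C=C(\C)[C@H](CC[C+](C)C)[Si](C)(C)c1ccccc1 | intermediate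
15 | beta-silyl cyclohexyl cation, charge at C2, silyl group at C3 trans to the side chain at C1 (not isolated) | CC(C)(C)[Si](c1ccccc1)(c1ccccc1)OC/C=C(\C)CC/C=C(\C)CC[C@@H]1[C+](C)[C@@H]([Si](C)(C)c2ccccc2)CCC1(C)C | intermediate
16 | tert-butyldiphenylsilyl ether of (2E,6E)-3,7-dimethyl-9-[(1S)-2,6,6-trimethylcyclohex-2-en-1-yl]nona-2,6-dien-1-ol | CC(C)(C)[Si](c1ccccc1)(c1ccccc1)OC/C=C(\C)CC/C=C(\C)CC[C@@H]1C(C)=CCCC1(C)C | intermediate
17 | (2E,6E)-3,7-dimethyl-9-[(1S)-2,6,6-trimethylcyclohex-2-en-1-yl]nona-2,6-dien-1-ol | OC/C=C(\C)CC/C=C(\C)CC[C@@H]1C(C)=CCCC1(C)C | intermediate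
18 | alpha-linolenic acid, (9Z,12Z,15Z)-octadeca-9,12,15-trienoic acid | CC/C=C\C/C=C\C/C=C\CCCCCCCC(=O)O | starting material
19 | linolenoyl O-acylisourea from 18 and DCC (not isolated) | CC/C=C\C/C=C\C/C=C\CCCCCCCC(=O)OC(=NC1CCCCC1)NC1CCCCC1 | intermediate
20 | (2E,6E)-3,7-dimethyl-9-[(1S)-2,6,6-trimethylcyclohex-2-en-1-yl]nona-2,6-dien-1-yl (9Z,12Z,15Z)-octadeca-9,12,15-trienoate | CC/C=C\C/C=C\C/C=C\CCCCCCCC(=O)OC/C=C(\C)CC/C=C(\C)CC[C@@H]1C(C)=CCCC1(C)C | target

Total step count: 11. Longest linear sequence: 11 steps, from 1 to 20.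

**Steps most likely to fail**

Step 9.
- Risk: the allylsilane may be oxidised in competition with the carboxylate. The tertiary cation may lose a proton before the ring closes. The cyclisation may also run on into the next alkene of the side chain.
- Fallback (known chemistry, from 10 back to 16): iodine–lithium exchange on 10 (t-BuLi, Et2O/pentane, −78 °C) gives the primary alkyllithium F1. F1 adds to acetone to give the tertiary alcohol (5S,6E,10E,14E)-16-[(tert-butyldiphenylsilyl)oxy]-5-[dimethyl(phenyl)silyl]-2,6,10,14-tetramethylhexadeca-6,10,14-trien-2-ol F2. Ionisation of F2 with SnCl4 and 2,6-di-tert-butyl-4-methylpyridine (CH2Cl2, −78 °C) is a classical Lewis acid induced, allylsilane-terminated cation–olefin cyclisation. It passes through the same cations 14 and 15, with the pyridine base suppressing protodesilylation, and returns to the route at 16.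

Step 5.
- Risk: the methyl group on the gamma carbon sits next to the reacting centre. It may erode facial selectivity or divert silicon into 1,6-addition.
- Fallback (auxiliary control instead of catalyst control, from 6 back to 9): saponification of 6 (LiOH, THF/MeOH/H2O) gives (2E,4E,8E,12E)-14-[(tert-butyldiphenylsilyl)oxy]-4,8,12-trimethyltetradeca-2,4,8,12-tetraenoic acid F3. Pivaloyl chloride and Et3N convert F3 into the mixed pivalic anhydride F4. F4 acylates commercial (S)-4-phenyl-1,3-oxazolidin-2-one (LiCl, THF) to give the N-tetraenoyl oxazolidinone F5.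
- Conjugate addition of the monosilylcopper reagent Li[PhMe2SiCuI] (from PhMe2SiLi and CuI·SMe2, THF, −78 °C) to the chelated s-cis conformer should occur on the face away from the phenyl group. This should give the (3S)-silyl imide F6. Reductive removal of the auxiliary with LiBH4 (Et2O, MeOH, 0 °C) returns to the route at 9.

Step 2.
- Risk: site selectivity among the three trisubstituted alkenes may be poor, and over-oxidation may lower throughput.
- Fallback (cleave the terminal alkene and rebuild it, from 2 back to 4): NBS in THF/H2O at 0 °C attacks the terminal alkene to give the racemic bromohydrin (6E,10E)-3-bromo-12-[(tert-butyldiphenylsilyl)oxy]-2,6,10-trimethyldodeca-6,10-dien-2-ol F7. K2CO3 in MeOH closes F7 to the racemic terminal epoxide F8. H5IO6 (THF/Et2O) cleaves F8 to (4E,8E)-10-[(tert-butyldiphenylsilyl)oxy]-4,8-dimethyldeca-4,8-dienal F9. An (E)-selective Wittig reaction of F9 with commercial 2-(triphenylphosphoranylidene)propanal (toluene, reflux) returns to the route at 4.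

**Further compounds**
F1 | step 9 | primary alkyllithium from 10 (not isolated) | CC(C)(C)[Si](c1ccccc1)(c1ccccc1)OC/C=C(\C)CC/C=C(\C)CC/C=C(\C)[C@H](CC[Li])[Si](C)(C)c1ccccc1
F2 | step 9 | (5S,6E,10E,14E)-16-[(tert-butyldiphenylsilyl)oxy]-5-[dimethyl(phenyl)silyl]-2,6,10,14-tetramethylhexadeca-6,10,14-trien-2-ol | CC(C)(C)[Si](c1ccccc1)(c1ccccc1)OC/C=C(\C)CC/C=C(\C)CC/C=C(\C)[C@H](CCC(C)(C)O)[Si](C)(C)c1ccccc1
F3 | step 5 | (2E,4E,8E,12E)-14-[(tert-butyldiphenylsilyl)oxy]-4,8,12-trimethyltetradeca-2,4,8,12-tetraenoic acid | CC(C)(C)[Si](c1ccccc1)(c1ccccc1)OC/C=C(\C)CC/C=C(\C)CC/C=C(\C)/C=C/C(=O)O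
F4 | step 5 | mixed pivalic anhydride of F3 (not isolated) | CC(C)(C)[Si](c1ccccc1)(c1ccccc1)OC/C=C(\C)CC/C=C(\C)CC/C=C(\C)/C=C/C(=O)OC(=O)C(C)(C)C
F5 | step 5 | (4S)-3-{(2E,4E,8E,12E)-14-[(tert-butyldiphenylsilyl)oxy]-4,8,12-trimethyltetradeca-2,4,8,12-tetraenoyl}-4-phenyl-1,3-oxazolidin-2-one | CC(C)(C)[Si](c1ccccc1)(c1ccccc1)OC/C=C(\C)CC/C=C(\C)CC/C=C(\C)/C=C/C(=O)N1[C@@H](c2ccccc2)COC1=O
F6 | step 5 | (4S)-3-{(3S,4E,8E,12E)-14-[(tert-butyldiphenylsilyl)oxy]-3-[dimethyl(phenyl)silyl]-4,8,12-trimethyltetradeca-4,8,12-trienoyl}-4-phenyl-1,3-oxazolidin-2-one | CC(C)(C)[Si](c1ccccc1)(c1ccccc1)OC/C=C(\C)CC/C=C(\C)CC/C=C(\C)[C@H](CC(=O)N1[C@@H](c2ccccc2)COC1=O)[Si](C)(C)c1ccccc1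
F7 | step 2 | (6E,10E)-3-bromo-12-[(tert-butyldiphenylsilyl)oxy]-2,6,10-trimethyldodeca-6,10-dien-2-ol (racemic) | CC(C)(C)[Si](c1ccccc1)(c1ccccc1)OC/C=C(\C)CC/C=C(\C)CCC(Br)C(C)(C)O
F8 | step 2 | terminal 10,11-epoxide of 2 (racemic) | CC(C)(C)[Si](c1ccccc1)(c1ccccc1)OC/C=C(\C)CC/C=C(\C)CCC1OC1(C)C
F9 | step 2 | (4E,8E)-10-[(tert-butyldiphenylsilyl)oxy]-4,8-dimethyldeca-4,8-dienal | CC(C)(C)[Si](c1ccccc1)(c1ccccc1)OC/C=C(\C)CC/C=C(\C)CCC=O
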